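**Assumption:** the target is taken exactly as drawn, all four centres S (2S,3S in each trans-dihydrobenzofuran). The chiral diene antipode in each Rh step is chosen to deliver the S adduct, to be confirmed by X-ray of bromide 7.

## Retrosynthetic overview

1. Target ⇐ desilylation ⇐ Suzuki coupling of the C5 aryl bromide 19 with (E)-styrenyl boronate 22 (stilbene installed last).
2. Both dihydrobenzofuran rings (B and A) close together in one operation from bis-carbinol 18: acid unmasks the phenols, each 4-hydroxybenzylic alcohol gives a p-quinone methide, and the ortho-phenol adds intramolecularly (oxa-Michael, 1,6-addition) to give the trans rings.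
3. Each carbinol ⇐ α,α-diaryl acetaldehyde + 4-(MOMO)phenyl organocerium; each aldehyde ⇐ nitroalkane (Nef).
4. The two diaryl-methine centres (C3′, then C3) ⇐ two catalyst-controlled Rh/chiral-diene 1,4-arylations of β-nitrostyrenes; the second is the fragment union (boronate 12 + nitroalkene 15).
5. Building blocks: 5-bromoresorcinol (used twice), 4-bromophenol, 5-bromosalicylaldehyde, 3,5-dihydroxybenzaldehyde.

Abbreviations: MOM = CH2OCH3; TIPS = Si(i-Pr)3; TBS = SiMe2t-Bu; Bpin = pinacol boronate. Unprimed locants refer to ring A, primed to ring B.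

## Route

**Step 1**
Reactants: 1, 5-bromoresorcinol
Product: 2, 2-bromo-4,6-dihydroxybenzaldehyde
Conditions: POCl3, DMF, MeCN, −15 °C → rt; then H2O, 50 °C
Reagents that add atoms: DMF, CN(C)C=O (formyl C); water, O (formyl O)
Why: Vilsmeier–Haack formylation goes para to one OH and ortho to the other (C4), by analogy with orcinol and with 1-bromo-3,5-dimethoxybenzene; this regiochemistry is not confirmed for 5-bromoresorcinol itself.

**Step 2**
Reactants: 2
Product: 3, 2-bromo-4,6-bis(methoxymethoxy)benzaldehyde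
Conditions: MOMCl, i-Pr2NEt, cat. DMAP, CH2Cl2, 0 → 40 °C
Reagents that add atoms: chloromethyl methyl ether, COCCl
Why: Williamson-type O-alkylation; MOM survives the later basic and organometallic steps and leaves in the acid step 16.

**Step 3**
Reactants: 3
Product: 4, (E)-1-bromo-3,5-bis(methoxymethoxy)-2-(2-nitrovinyl)benzene
Conditions: MeNO2 (solvent), NH4OAc, 95 °C
Reagents that add atoms: nitromethane, C[N+](=O)[O-]
Why: Henry condensation–dehydration gives the thermodynamic E-nitrostyrene.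

**Step 4**
Reactants: 1, 5-bromoresorcinol
Product: 5, 1-bromo-3,5-bis(triisopropylsilyloxy)benzene
Conditions: TIPSCl, imidazole, DMF, rt
Reagents that add atoms: TIPSCl, CC(C)[Si](Cl)(C(C)C)C(C)C
Why: Phenol silylation; bulky TIPS is acid-stable and later shields this resorcinol ring from Friedel–Crafts side reactions.

**Step 5**
Reactants: 5
Product: 6, [3,5-bis(triisopropylsilyloxy)phenyl]boronic acid
Conditions: n-BuLi, THF, −78 °C; B(Oi-Pr)3; aq NH4Cl
Reagents that add atoms: triisopropyl borate, CC(C)OB(OC(C)C)OC(C)C; water, O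
Why: Br–Li exchange then borylation and hydrolysis.

**Step 6**
Reactants: 4; 6 (2.5 equiv)
Product: 7, (S)-1-bromo-3,5-bis(methoxymethoxy)-2-{2-nitro-1-[3,5-bis(triisopropylsilyloxy)phenyl]ethyl}benzene
Conditions: [RhCl(C2H4)2]2 (3 mol %), chiral diene (Ph-bod*, 6.6 mol %), aq K3PO4 (0.5 equiv), dioxane/H2O 10:1, 50 °C
Reagents that add atoms: none
Why: Hayashi–Miyaura asymmetric 1,4-arylation of a nitroalkene; the chiral diene–Rh–aryl species selects the alkene face and sets C3′ as S.

**Step 7**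
Reactants: 7
Product: 8, (S)-2-[2-bromo-4,6-bis(methoxymethoxy)phenyl]-2-[3,5-bis(triisopropylsilyloxy)phenyl]acetaldehyde
Conditions: NaOMe (1.05 equiv), MeOH/CH2Cl2, −20 °C; O3, −78 °C; Me2S; used crude and cold
Reagents that add atoms: ozone, [O-][O+]=O (carbonyl O)
Why: Nef reaction by ozonolysis of the nitronate; the nitronate stage does not touch the C3′–H, and the epimerisable aldehyde is kept neutral and cold.

**Step 8**
Reactants: 9, 4-bromophenol
Product: 10, 1-bromo-4-(methoxymethoxy)benzene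
Conditions: MOMCl, i-Pr2NEt, CH2Cl2, 0 °C → rt
Reagents that add atoms: chloromethyl methyl ether, COCCl
Why: Phenol protection; this MOM is later removed to give the free 4-OH needed for p-quinone methide formation.

**Step 9**
Reactants: 8; 10 (as ArMgBr, 2 equiv)
Product: 11, (2S)-2-[2-bromo-4,6-bis(methoxymethoxy)phenyl]-1-[4-(methoxymethoxy)phenyl]-2-[3,5-bis(triisopropylsilyloxy)phenyl]ethan-1-ol (C1 epimers)
Conditions: 10, Mg, THF; CeCl3, THF, −78 °C; add 8; −78 → −20 °C
Reagents that add atoms: none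
Why: Organocerium 1,2-addition is fast and weakly basic, so C3′ is not enolised; the carbinol centre is uncontrolled on purpose because it is erased in step 16.

**Step 10**
Reactants: 11
Product: 12, (2S)-2-[2-(Bpin)-4,6-bis(methoxymethoxy)phenyl]-1-[4-(methoxymethoxy)phenyl]-2-[3,5-bis(triisopropylsilyloxy)phenyl]ethan-1-ol
Conditions: B2pin2, Pd(dppf)Cl2 (5 mol %), KOAc, dioxane, 90 °C
Reagents that add atoms: bis(pinacolato)diboron, CC1(C)OB(B2OC(C)(C)C(C)(C)O2)OC1(C)C
Why: Miyaura borylation; the weak base leaves the free alcohol, MOM and TIPS groups alone.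

**Step 11**
Reactants: 13, 5-bromosalicylaldehyde
Product: 14, 5-bromo-2-(methoxymethoxy)benzaldehyde
Conditions: MOMCl, i-Pr2NEt, CH2Cl2, 0 °C → rt
Reagents that add atoms: chloromethyl methyl ether, COCCl
Why: Phenol protection before the Henry and Rh steps.

**Step 12**
Reactants: 14
Product: 15, (E)-4-bromo-1-(methoxymethoxy)-2-(2-nitrovinyl)benzene
Conditions: MeNO2, NH4OAc, 95 °C
Reagents that add atoms: nitromethane, C[N+](=O)[O-]
Why: Henry condensation–dehydration to the E-nitrostyrene.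

**Step 13 (fragment union)**
Reactants: 12; 15 (1.5 equiv)
Product: 16, (2S)-2-{2-[(1S)-1-(5-bromo-2-(methoxymethoxy)phenyl)-2-nitroethyl]-4,6-bis(methoxymethoxy)phenyl}-1-[4-(methoxymethoxy)phenyl]-2-[3,5-bis(triisopropylsilyloxy)phenyl]ethan-1-ol
Conditions: [RhCl(C2H4)2]2 (5 mol %), chiral diene (Ph-bod*, antipode chosen for S), aq K3PO4, dioxane/H2O 10:1, 60 °C
Reagents that add atoms: none
Why: Second Hayashi–Miyaura 1,4-arylation; the catalyst sets C3 as S and Rh(I) leaves both aryl bromides alone.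

**Step 14**
Reactants: 16
Product: 17, (2S)-2-[5-bromo-2-(methoxymethoxy)phenyl]-2-{2-[(1S)-2-hydroxy-2-(4-(methoxymethoxy)phenyl)-1-(3,5-bis(triisopropylsilyloxy)phenyl)ethyl]-3,5-bis(methoxymethoxy)phenyl}acetaldehyde
Conditions: NaOMe, MeOH/CH2Cl2, −20 °C; O3, −78 °C; Me2S; used crude
Reagents that add atoms: ozone, [O-][O+]=O
Why: Nef reaction via nitronate ozonolysis as in step 7; any seven-membered lactol with the free OH is harmless because it reopens in step 15.

**Step 15**
Reactants: 17; 10 (as ArMgBr, 4 equiv)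
Product: 18, (2S)-2-[5-bromo-2-(methoxymethoxy)phenyl]-2-{2-[(1S)-2-hydroxy-2-(4-(methoxymethoxy)phenyl)-1-(3,5-bis(triisopropylsilyloxy)phenyl)ethyl]-3,5-bis(methoxymethoxy)phenyl}-1-[4-(methoxymethoxy)phenyl]ethan-1-ol (carbinol epimers)
Conditions: ArMgBr (from 10, Mg), CeCl3, THF, −78 → −20 °C
Reagents that add atoms: none
Why: Organocerium 1,2-addition without enolisation of C3; both carbinol centres are mixtures that converge in the next step.

**Step 16 (key step: both rings)**
Reactants: 18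
Product: 19, 4-[(2S,3S)-5-bromo-3-{(2S,3S)-6-hydroxy-2-(4-hydroxyphenyl)-3-[3,5-bis(triisopropylsilyloxy)phenyl]-2,3-dihydro-1-benzofuran-4-yl}-2,3-dihydro-1-benzofuran-2-yl]phenol
Conditions: 3 M aq HCl/MeOH/THF (1:5:5), 45 °C
Reagents that add atoms: none
Why: All five MOM groups are cleaved, each 4-hydroxybenzylic alcohol dehydrates to a p-quinone methide, and the adjacent phenol closes the ring by intramolecular oxa-Michael (1,6-) addition. The addition is reversible, so the thermodynamic 2,3-trans isomer forms and C2′ and C2 are set S relative to the fixed C3′ and C3. Only the five-membered O-closures are geometrically feasible for the two phenols.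

**Step 17**
Reactants: 20, 3,5-dihydroxybenzaldehyde
Product: 21, 3,5-bis(tert-butyldimethylsilyloxy)benzaldehyde
Conditions: TBSCl, imidazole, DMF, rt
Reagents that add atoms: TBSCl, CC(C)(C)[Si](C)(C)Cl
Why: Phenol silylation.

**Step 18**
Reactants: 21
Product: 22, (E)-2-[3,5-bis(tert-butyldimethylsilyloxy)styryl]-4,4,5,5-tetramethyl-1,3,2-dioxaborolane
Conditions: CH2(Bpin)2, LiTMP, THF, 0 °C; then 21, −78 °C → rt
Reagents that add atoms: bis(pinacolatoboryl)methane, CC1(C)OB(CB2OC(C)(C)C(C)(C)O2)OC1(C)C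
Why: Boron-Wittig olefination gives the E-alkenyl boronate.

**Step 19**
Reactants: 19; 22 (1.5 equiv)
Product: 23, the bis-TIPS/bis-TBS ether of the target (5-[(E)-3,5-bis(TBSO)styryl] analogue of 19)
Conditions: SPhos Pd G2 (5 mol %), K3PO4, dioxane/H2O 5:1, 60 °C, degassed
Reagents that add atoms: none
Why: Suzuki–Miyaura coupling tolerates the free phenols and retains the E-alkene geometry; partial loss of silyl groups here does not matter.

**Step 20**
Reactants: 23
Product: 24, trans-diptoindonesin B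
Conditions: TBAF (6 equiv), AcOH (6 equiv), THF, 0 °C → rt
Reagents that add atoms: none
Why: Buffered fluoride desilylation removes the four silyl ethers without acid or strong base, sparing the stilbene and both trans rings.

## Compound list

1 | 5-bromoresorcinol | Oc1cc(O)cc(Br)c1 | starting material
2 | 2-bromo-4,6-dihydroxybenzaldehyde | O=Cc1c(O)cc(O)cc1Br | intermediate
3 | 2-bromo-4,6-bis(methoxymethoxy)benzaldehyde | O=Cc1c(OCOC)cc(OCOC)cc1Br | intermediate
4 | (E)-1-bromo-3,5-bis(MOMO)-2-(2-nitrovinyl)benzene | [O-][N+](=O)/C=C/c1c(OCOC)cc(OCOC)cc1Br | intermediate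
5 | 1-bromo-3,5-bis(TIPSO)benzene | Brc1cc(O[Si](C(C)C)(C(C)C)C(C)C)cc(O[Si](C(C)C)(C(C)C)C(C)C)c1 | intermediate
6 | [3,5-bis(TIPSO)phenyl]boronic acid | OB(O)c1cc(O[Si](C(C)C)(C(C)C)C(C)C)cc(O[Si](C(C)C)(C(C)C)C(C)C)c1 | intermediate
7 | (S)-nitroalkane | COCOc1cc(OCOC)cc(Br)c1[C@H](c1cc(O[Si](C(C)C)(C(C)C)C(C)C)cc(O[Si](C(C)C)(C(C)C)C(C)C)c1)C[N+](=O)[O-] | intermediate
8 | (S)-diarylacetaldehyde | COCOc1cc(OCOC)cc(Br)c1[C@H](c1cc(O[Si](C(C)C)(C(C)C)C(C)C)cc(O[Si](C(C)C)(C(C)C)C(C)C)c1)C=O | intermediate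
9 | 4-bromophenol | Oc1ccc(Br)cc1 | starting material
10 | 1-bromo-4-(methoxymethoxy)benzene | COCOc1ccc(Br)cc1 | intermediate
11 | (2S)-bromo carbinol (C1 epimers) | COCOc1cc(OCOC)cc(Br)c1[C@H](c1cc(O[Si](C(C)C)(C(C)C)C(C)C)cc(O[Si](C(C)C)(C(C)C)C(C)C)c1)C(O)c1ccc(OCOC)cc1 | intermediate
12 | (2S)-Bpin carbinol | COCOc1cc(OCOC)cc(B2OC(C)(C)C(C)(C)O2)c1[C@H](c1cc(O[Si](C(C)C)(C(C)C)C(C)C)cc(O[Si](C(C)C)(C(C)C)C(C)C)c1)C(O)c1ccc(OCOC)cc1 | intermediate
13 | 5-bromosalicylaldehyde | O=Cc1cc(Br)ccc1O | starting material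
14 | 5-bromo-2-(methoxymethoxy)benzaldehyde | COCOc1ccc(Br)cc1C=O | intermediate
15 | (E)-4-bromo-1-(MOMO)-2-(2-nitrovinyl)benzene | COCOc1ccc(Br)cc1/C=C/[N+](=O)[O-] | intermediate
16 | (S,S)-nitroalkane carbinol | COCOc1ccc(Br)cc1[C@@H](C[N+](=O)[O-])c1cc(OCOC)cc(OCOC)c1[C@H](c1cc(O[Si](C(C)C)(C(C)C)C(C)C)cc(O[Si](C(C)C)(C(C)C)C(C)C)c1)C(O)c1ccc(OCOC)cc1 | intermediate
17 | (S,S)-aldehyde carbinol | COCOc1ccc(Br)cc1[C@@H](C=O)c1cc(OCOC)cc(OCOC)c1[C@H](c1cc(O[Si](C(C)C)(C(C)C)C(C)C)cc(O[Si](C(C)C)(C(C)C)C(C)C)c1)C(O)c1ccc(OCOC)cc1 | intermediate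
18 | (S,S)-bis-carbinol | COCOc1ccc(Br)cc1[C@@H](C(O)c1ccc(OCOC)cc1)c1cc(OCOC)cc(OCOC)c1[C@H](c1cc(O[Si](C(C)C)(C(C)C)C(C)C)cc(O[Si](C(C)C)(C(C)C)C(C)C)c1)C(O)c1ccc(OCOC)cc1 | intermediate
19 | (2S,3S,2′S,3′S)-bromo bis(dihydrobenzofuran), Ar3 bis-TIPS | Oc1ccc([C@H]2Oc3ccc(Br)cc3[C@@H]2c2cc(O)cc3c2[C@H](c2cc(O[Si](C(C)C)(C(C)C)C(C)C)cc(O[Si](C(C)C)(C(C)C)C(C)C)c2)[C@@H](c2ccc(O)cc2)O3)cc1 | intermediate
20 | 3,5-dihydroxybenzaldehyde | O=Cc1cc(O)cc(O)c1 | starting material
21 | 3,5-bis(TBSO)benzaldehyde | O=Cc1cc(O[Si](C)(C)C(C)(C)C)cc(O[Si](C)(C)C(C)(C)C)c1 | intermediate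
22 | (E)-3,5-bis(TBSO)styryl-Bpin | CC1(C)OB(/C=C/c2cc(O[Si](C)(C)C(C)(C)C)cc(O[Si](C)(C)C(C)(C)C)c2)OC1(C)C | intermediate
23 | tetrasilyl ether of target | Oc1ccc([C@H]2Oc3ccc(/C=C/c4cc(O[Si](C)(C)C(C)(C)C)cc(O[Si](C)(C)C(C)(C)C)c4)cc3[C@@H]2c2cc(O)cc3c2[C@H](c2cc(O[Si](C(C)C)(C(C)C)C(C)C)cc(O[Si](C(C)C)(C(C)C)C(C)C)c2)[C@@H](c2ccc(O)cc2)O3)cc1 | intermediate
24 | trans-diptoindonesin B | Oc1ccc([C@H]2Oc3ccc(/C=C/c4cc(O)cc(O)c4)cc3[C@@H]2c2cc(O)cc3c2[C@H](c2cc(O)cc(O)c2)[C@@H](c2ccc(O)cc2)O3)cc1 | target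

## Summary

- **Total steps:** 20.
- **Longest linear sequence:** 13 (steps 1, 2, 3, 6, 7, 9, 10, 13, 14, 15, 16, 19, 20), which is 65 % of the total.
- **Side branches:** steps 4–5, 8, 11–12, 17–18.

**Three steps most likely to fail, with fallbacks**

1. **Step 6** (Rh arylation of a 2,6-disubstituted nitrostyrene; the hindered β-carbon may react slowly or with poor ee). Fallback: set C3′ by asymmetric hydride delivery instead of C–C formation. Add the Grignard from 5 to aldehyde 2, oxidise to the 2-hydroxybenzophenone, and convert with Ph3P=CHCO2Et to the 4-aryl-5-bromocoumarin. Then do a CuH/DTBM-SEGPHOS conjugate reduction to the 4-arylchromanone, followed by DIBAL, dehydration to the 4H-chromene and ozonolysis to the aldehyde/lactol equivalent of 8.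

2. **Step 13** (ortho-hindered boronate that already carries a stereocentre; protodeboronation or mismatched double stereodifferentiation). Fallback: reverse the roles and close ring B first. Cyclise 11 under the step-16 conditions to the 4-bromo-dihydrobenzofuran, silylate, convert Br to CHO (n-BuLi, DMF), and run a Henry reaction. Then add the unhindered 5-bromo-2-(MOMO)phenylboronic acid to this rigid nitroalkene under the same Rh catalysis, and build ring A afterwards.

3. **Step 16** (double deprotection and cyclisation under acid; possible E1 loss of the C3–H with erosion of ee, or Friedel–Crafts capture of the quinone methide by a neighbouring arene). Fallback: close the rings one at a time under base, not acid. Carry the participating oxygens as TBS ethers (using 4-TBSO-phenyl organometallic), acetylate the carbinol, and trigger with TBAF. Fluoride-induced 1,6-elimination of acetate gives the neutral p-quinone methide and the phenoxide adds in the same pot, ring B at the stage of 11 and ring A at the stage of 18.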